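## Retrosynthetic overview

1. Target 35 comes from 34 by C7‑OH‑directed epoxidation of the Z‑C8=C9 olefin; 34 comes from a Nozaki–Hiyama–Kishi union (C4–C12) of bicyclic enol triflate 26 with epoxy‑aldehyde 32.
2. The nine‑membered ring is closed by ring‑closing metathesis (C8=C9) of diene 24; this is the key ring closure.
3. Diene 24 comes from Achmatowicz pyranone 16 by anti‑selective conjugate addition of the dienyl unit (from 12, C9–C11/C19), enolate alkylation with iodide 9 (C5–C8), acetal‑to‑acetate exchange and enol triflation.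
4. Fragments: 9 (C7 from Sharpless epoxidation and reductive opening), 32 (C13 by lipase resolution, C14 by Shi epoxidation, CHO by ozonolysis), 16 (C1 by dynamic kinetic acylation).
5. Ring order: pyranone (step 9), side‑chain oxirane (step 21, carried in with 32), nine‑membered carbocycle (step 17), ring oxirane (step 25).

Assumption: the SMILES defines CNP0134792.1 (xenicane numbering C1–C19 is used), and in step 10 the catalyst antipode that gives the (R)‑ester is used, its sense to be confirmed by optical rotation before scale‑up.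

## Route

**Step 1**
Reactants: 1 tert‑butyl(but‑3‑yn‑1‑yloxy)dimethylsilane
Product: 3 (E)‑5‑[(tert‑butyldimethylsilyl)oxy]‑3‑methylpent‑2‑en‑1‑ol, via alkenylalane 2 (not isolated)
Conditions: Me3Al, Cp2ZrCl2 (0.25 equiv), CH2Cl2, 0 °C → rt; then (CH2O)n, 0 °C → rt
Reagents that add atoms: trimethylaluminium C[Al](C)C; formaldehyde (as paraformaldehyde) C=O
Why: Negishi Zr‑catalysed carboalumination adds Me and Al syn across the terminal alkyne (Me to the internal carbon) and the alkenylalane is hydroxymethylated with retention, giving only the E‑allylic alcohol.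

**Step 2**
Reactants: 3 (E)‑5‑[(tert‑butyldimethylsilyl)oxy]‑3‑methylpent‑2‑en‑1‑ol
Product: 4 [(2S,3S)‑3‑{2‑[(tert‑butyldimethylsilyl)oxy]ethyl}‑3‑methyloxiran‑2‑yl]methanol
Conditions: Ti(OiPr)4 (10 mol %), L‑(+)‑DET (12 mol %), TBHP, 4 Å MS, CH2Cl2, −20 °C
Reagents that add atoms: tert‑butyl hydroperoxide CC(C)(C)OO
Why: Sharpless asymmetric epoxidation of a geraniol‑type E‑allylic alcohol with L‑(+)‑tartrate gives the (2S,3S)‑epoxide, which fixes the future C7.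

**Step 3**
Reactants: 4 [(2S,3S)‑3‑{2‑[(tert‑butyldimethylsilyl)oxy]ethyl}‑3‑methyloxiran‑2‑yl]methanol
Product: 5 tert‑butyl{2‑[(2S,3R)‑3‑(iodomethyl)‑2‑methyloxiran‑2‑yl]ethoxy}dimethylsilane
Conditions: I2, PPh3, imidazole, THF, 0 °C
Reagents that add atoms: iodine II
Why: Appel‑type iodination of the primary alcohol under imidazole buffering leaves the epoxide and both stereocentres untouched (descriptor change is a CIP effect only).

**Step 4**
Reactants: 5 tert‑butyl{2‑[(2S,3R)‑3‑(iodomethyl)‑2‑methyloxiran‑2‑yl]ethoxy}dimethylsilane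
Product: 6 (3S)‑5‑[(tert‑butyldimethylsilyl)oxy]‑3‑methylpent‑1‑en‑3‑ol
Conditions: Zn dust, AcOH (2 equiv), EtOH, rt
Reagents that add atoms: none
Why: Zinc insertion into the C–I bond and β‑elimination (reductive epoxide opening) gives the vinyl carbinol, and the tertiary C–O bond is never broken so the (S) configuration is retained.

**Step 5**
Reactants: 6 (3S)‑5‑[(tert‑butyldimethylsilyl)oxy]‑3‑methylpent‑1‑en‑3‑ol
Product: 7 (3S)‑3‑methylpent‑4‑ene‑1,3‑diol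
Conditions: TBAF, THF, rt
Reagents that add atoms: none
Why: Fluoride desilylation of the primary TBS ether is clean and does not touch the tertiary allylic alcohol.

**Step 6**
Reactants: 7 (3S)‑3‑methylpent‑4‑ene‑1,3‑diol
Product: 8 (3S)‑5‑iodo‑3‑methylpent‑1‑en‑3‑ol
Conditions: I2, PPh3, imidazole, CH2Cl2, 0 °C
Reagents that add atoms: iodine II
Why: Appel iodination is selective for the primary hydroxyl because the hindered tertiary alcohol does not form the alkoxyphosphonium salt at 0 °C.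

**Step 7**
Reactants: 8 (3S)‑5‑iodo‑3‑methylpent‑1‑en‑3‑ol
Product: 9 triethyl{[(3S)‑5‑iodo‑3‑methylpent‑1‑en‑3‑yl]oxy}silane
Conditions: TESOTf, 2,6‑lutidine, CH2Cl2, −78 → 0 °C
Reagents that add atoms: triethylsilyl triflate CC[Si](CC)(CC)OS(=O)(=O)C(F)(F)F
Why: Silyl triflate silylation is the standard way to cap a tertiary alcohol, and the bulky OTES group later keeps the adjacent vinyl group from initiating metathesis.

**Step 8**
Reactants: 10 2,3‑dibromoprop‑1‑ene; 11 vinylmagnesium bromide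
Product: 12 2‑bromopenta‑1,4‑diene
Conditions: CuI (5 mol %), THF, 0 °C
Reagents that add atoms: none
Why: Copper‑catalysed allylic substitution by the vinyl Grignard takes place only at the allylic C–Br bond (SN2 and SN2′ give the same product), leaving the vinylic bromide.

**Step 9**
Reactants: 13 furfuryl alcohol
Product: 14 6‑hydroxy‑2H‑pyran‑3(6H)‑one (racemic lactol)
Conditions: NBS, NaHCO3, NaOAc, THF/H2O (4:1), 0 °C
Reagents that add atoms: water O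
Why: Achmatowicz oxidative ring expansion of a furfuryl alcohol gives the pyranone lactol directly.

**Step 10**
Reactants: 14 6‑hydroxy‑2H‑pyran‑3(6H)‑one
Product: 15 (R)‑6‑(isobutyryloxy)‑2H‑pyran‑3(6H)‑one
Conditions: isobutyric anhydride, chiral isothiourea catalyst (benzotetramisole type, 5 mol %), iPr2NEt, CHCl3, 0 °C
Reagents that add atoms: isobutyric anhydride CC(C)C(=O)OC(=O)C(C)C
Why: Acylative dynamic kinetic resolution works because the lactol enantiomers interconvert by ring opening while the chiral acyl‑transfer catalyst acylates one of them, which sets the acetal carbon (future C1).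

**Step 11**
Reactants: 15 (R)‑6‑(isobutyryloxy)‑2H‑pyran‑3(6H)‑one
Product: 16 (S)‑6‑[(4‑methoxybenzyl)oxy]‑2H‑pyran‑3(6H)‑one
Conditions: Pd2(dba)3·CHCl3 (2.5 mol %), PPh3 (10 mol %), 4‑methoxybenzyl alcohol (2 equiv), CH2Cl2, 0 °C
Reagents that add atoms: 4‑methoxybenzyl alcohol COc1ccc(CO)cc1
Why: Pd(0)‑catalysed allylic substitution (Tsuji–Trost type glycosylation) proceeds by double inversion, so the acetal is exchanged with net retention (the R to S change is a CIP effect).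

**Step 12**
Reactants: 16 (S)‑6‑[(4‑methoxybenzyl)oxy]‑2H‑pyran‑3(6H)‑one; 12 2‑bromopenta‑1,4‑diene
Product: 18 (5R,6S)‑6‑[(4‑methoxybenzyl)oxy]‑5‑(penta‑1,4‑dien‑2‑yl)‑3‑[(trimethylsilyl)oxy]‑5,6‑dihydro‑2H‑pyran, via Grignard reagent 17 (not isolated)
Conditions: 12, Mg, THF, 40 °C; then CuBr·SMe2 (10 mol %), TMSCl, HMPA, 16, THF, −78 °C; Et3N quench
Reagents that add atoms: chlorotrimethylsilane C[Si](C)(C)Cl
Why: TMSCl‑accelerated copper‑catalysed conjugate addition delivers the alkenyl group anti to the pseudoaxial C6 alkoxy group (5,6‑trans, sets C11a) and traps the enolate regiospecifically as the silyl enol ether.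

**Step 13**
Reactants: 18 (5R,6S)‑6‑[(4‑methoxybenzyl)oxy]‑5‑(penta‑1,4‑dien‑2‑yl)‑3‑[(trimethylsilyl)oxy]‑5,6‑dihydro‑2H‑pyran; 9 triethyl{[(3S)‑5‑iodo‑3‑methylpent‑1‑en‑3‑yl]oxy}silane
Product: 20 (4S,5R,6S)‑6‑[(4‑methoxybenzyl)oxy]‑4‑[(3S)‑3‑methyl‑3‑(triethylsilyloxy)pent‑4‑en‑1‑yl]‑5‑(penta‑1,4‑dien‑2‑yl)dihydro‑2H‑pyran‑3(4H)‑one, via lithium enolate 19 (not isolated)
Conditions: MeLi (1.05 equiv), THF, 0 °C; then DMPU, 9 (1.5 equiv), −40 → 0 °C
Reagents that add atoms: none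
Why: MeLi cleavage of the silyl enol ether gives the regiodefined lithium enolate, whose SN2 alkylation by the primary iodide occurs anti to the neighbouring C5 substituent (4,5‑trans, sets C4a).

**Step 14**
Reactants: 20 (4S,5R,6S)‑6‑[(4‑methoxybenzyl)oxy]‑4‑[(3S)‑3‑methyl‑3‑(triethylsilyloxy)pent‑4‑en‑1‑yl]‑5‑(penta‑1,4‑dien‑2‑yl)dihydro‑2H‑pyran‑3(4H)‑one
Product: 21 (4S,5R)‑6‑hydroxy‑4‑[(3S)‑3‑methyl‑3‑(triethylsilyloxy)pent‑4‑en‑1‑yl]‑5‑(penta‑1,4‑dien‑2‑yl)dihydro‑2H‑pyran‑3(4H)‑one (anomer mixture)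
Conditions: DDQ (1.3 equiv), CH2Cl2/pH 7 buffer (10:1), 0 °C → rt
Reagents that add atoms: none
Why: Oxidative cleavage of the PMB acetal by DDQ (benzylic hydride abstraction then hydrolysis) unmasks the lactol at a stage with no acid‑sensitive oxiranes or enol ether, and a six‑membered keto‑lactol stays closed.

**Step 15**
Reactants: 21 (4S,5R)‑6‑hydroxy‑4‑[(3S)‑3‑methyl‑3‑(triethylsilyloxy)pent‑4‑en‑1‑yl]‑5‑(penta‑1,4‑dien‑2‑yl)dihydro‑2H‑pyran‑3(4H)‑one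
Product: 22 (2R,3R,4S)‑4‑[(3S)‑3‑methyl‑3‑(triethylsilyloxy)pent‑4‑en‑1‑yl]‑5‑oxo‑3‑(penta‑1,4‑dien‑2‑yl)tetrahydro‑2H‑pyran‑2‑yl acetate
Conditions: Ac2O, Et3N, DMAP (cat.), CH2Cl2, −20 → 0 °C; minor anomer removed by chromatography
Reagents that add atoms: acetic anhydride CC(=O)OC(C)=O
Why: Base‑mediated acylation of the mutarotating lactol takes the more nucleophilic equatorial anomer, which is the 2,3‑trans acetate and carries the C1 configuration of the target.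

**Step 16**
Reactants: 22 (2R,3R,4S)‑4‑[(3S)‑3‑methyl‑3‑(triethylsilyloxy)pent‑4‑en‑1‑yl]‑5‑oxo‑3‑(penta‑1,4‑dien‑2‑yl)tetrahydro‑2H‑pyran‑2‑yl acetate
Product: 24 (2R,3R,4S)‑4‑[(3S)‑3‑methyl‑3‑(triethylsilyloxy)pent‑4‑en‑1‑yl]‑3‑(penta‑1,4‑dien‑2‑yl)‑5‑(triflyloxy)‑3,4‑dihydro‑2H‑pyran‑2‑yl acetate, via potassium enolate 23 (not isolated)
Conditions: KHMDS (1.1 equiv), THF, −78 °C; Comins' reagent (1.2 equiv), −78 °C
Reagents that add atoms: Comins' reagent FC(F)(F)S(=O)(=O)N(c1ccc(Cl)cn1)S(=O)(=O)C(F)(F)F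
Why: Kinetic deprotonation goes to the unhindered, oxygen‑activated OCH2 and not to the tertiary C4–H, and O‑triflation at −78 °C gives the enol triflate that already holds the C3=C4 enol ether.

**Step 17**
Reactants: 24 (2R,3R,4S)‑4‑[(3S)‑3‑methyl‑3‑(triethylsilyloxy)pent‑4‑en‑1‑yl]‑3‑(penta‑1,4‑dien‑2‑yl)‑5‑(triflyloxy)‑3,4‑dihydro‑2H‑pyran‑2‑yl acetate
Product: 25 (1R,4aS,7S,11aR,8Z)‑7‑methyl‑11‑methylene‑7‑(triethylsilyloxy)‑4‑(triflyloxy)‑1,4a,5,6,7,10,11,11a‑octahydrocyclonona[c]pyran‑1‑yl acetate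
Conditions: Grubbs II (10 mol % in two portions), 1,4‑benzoquinone (10 mol %), CH2Cl2 (1 mM), 40 °C, argon sparge
Reagents that add atoms: none
Why: In this ring‑closing metathesis the ruthenium loads on the unhindered allyl terminus and closes onto the vinyl group next to the silyloxy quaternary carbon, the nine‑membered ring can only hold the Z olefin, and the 1,1‑disubstituted methylene is out of reach of the C9 carbene.

**Step 18**
Reactants: 25 (1R,4aS,7S,11aR,8Z)‑7‑methyl‑11‑methylene‑7‑(triethylsilyloxy)‑4‑(triflyloxy)‑1,4a,5,6,7,10,11,11a‑octahydrocyclonona[c]pyran‑1‑yl acetate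
Product: 26 (1R,4aS,7S,11aR,8Z)‑7‑hydroxy‑7‑methyl‑11‑methylene‑4‑(triflyloxy)‑1,4a,5,6,7,10,11,11a‑octahydrocyclonona[c]pyran‑1‑yl acetate
Conditions: HF·pyridine, pyridine, THF, 0 °C → rt
Reagents that add atoms: none
Why: Buffered HF·pyridine removes the tertiary TES ether before any oxirane is present and leaves the enol triflate and anomeric acetate intact.

**Step 19**
Reactants: 27 3‑methylbut‑2‑enal; 11 vinylmagnesium bromide
Product: 28 5‑methylhexa‑1,4‑dien‑3‑ol (racemic)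
Conditions: THF, −78 → 0 °C; aq. NH4Cl
Reagents that add atoms: none
Why: Vinyl Grignard reagents add 1,2 to β,β‑disubstituted enals.

**Step 20**
Reactants: 28 5‑methylhexa‑1,4‑dien‑3‑ol
Product: 29 (3R)‑5‑methylhexa‑1,4‑dien‑3‑yl acetate
Conditions: Novozym 435 (CAL‑B), vinyl acetate (3 equiv), hexane, rt, stopped at about 50 % conversion (at most 50 % yield); chromatography
Reagents that add atoms: vinyl acetate C=COC(C)=O
Why: Lipase kinetic resolution follows the Kazlauskas rule (vinyl as medium, 2‑methylpropenyl as large group), so the (R)‑alcohol is acylated and gives the C13 acetate directly.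

**Step 21**
Reactants: 29 (3R)‑5‑methylhexa‑1,4‑dien‑3‑yl acetate
Product: 30 (1R)‑1‑[(2R)‑3,3‑dimethyloxiran‑2‑yl]prop‑2‑en‑1‑yl acetate
Conditions: D‑fructose‑derived Shi ketone (30 mol %), Oxone, K2CO3, Bu4NHSO4, MeCN/dimethoxymethane/aq. buffer (pH 10.5), 0 °C
Reagents that add atoms: potassium peroxymonosulfate (Oxone) [K+].[O-]S(=O)(=O)OO
Why: Shi asymmetric epoxidation attacks only the electron‑rich trisubstituted olefin, the D‑fructose ketone gives the (R)‑oxirane carbon (C14) by the spiro transition‑state model, and this agrees with the substrate's preference for attack anti to the allylic acetate (erythro).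

**Step 22**
Reactants: 30 (1R)‑1‑[(2R)‑3,3‑dimethyloxiran‑2‑yl]prop‑2‑en‑1‑yl acetate
Product: 32 (1S)‑1‑[(2R)‑3,3‑dimethyloxiran‑2‑yl]‑2‑oxoethyl acetate, via ozonide 31 (not isolated)
Conditions: O3, CH2Cl2, −78 °C; Me2S, −78 °C → rt; used crude at once
Reagents that add atoms: ozone [O-][O+]=O
Why: Ozonolysis with reductive work‑up converts the remaining vinyl group into the aldehyde without touching the oxirane, the acetate or either stereocentre.

**Step 23**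
Reactants: 26 (1R,4aS,7S,11aR,8Z)‑7‑hydroxy‑7‑methyl‑11‑methylene‑4‑(triflyloxy)‑1,4a,5,6,7,10,11,11a‑octahydrocyclonona[c]pyran‑1‑yl acetate; 32 (1S)‑1‑[(2R)‑3,3‑dimethyloxiran‑2‑yl]‑2‑oxoethyl acetate
Product: 33 (1R,4aS,7S,11aR,8Z)‑4‑[(1R,2R)‑2‑acetoxy‑2‑((2R)‑3,3‑dimethyloxiran‑2‑yl)‑1‑hydroxyethyl]‑7‑hydroxy‑7‑methyl‑11‑methylene‑1,4a,5,6,7,10,11,11a‑octahydrocyclonona[c]pyran‑1‑yl acetate
Conditions: CrCl2 (8 equiv), NiCl2 (2 mol %), 32 (2 equiv), degassed DMF, rt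
Reagents that add atoms: none
Why: The Nozaki–Hiyama–Kishi Ni/Cr coupling joins the enol triflate to the aldehyde in the presence of esters, free hydroxyl and oxirane, and polar Felkin–Anh addition anti to the α‑acetoxy group gives the 12,13‑anti (12R) carbinol; any 13→12 acetyl migration is harmless because both oxygens end as acetates.

**Step 24**
Reactants: 33 (1R,4aS,7S,11aR,8Z)‑4‑[(1R,2R)‑2‑acetoxy‑2‑((2R)‑3,3‑dimethyloxiran‑2‑yl)‑1‑hydroxyethyl]‑7‑hydroxy‑7‑methyl‑11‑methylene‑1,4a,5,6,7,10,11,11a‑octahydrocyclonona[c]pyran‑1‑yl acetate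
Product: 34 (1R,4aS,7S,11aR,8Z)‑4‑[(1R,2R)‑1,2‑diacetoxy‑2‑((2R)‑3,3‑dimethyloxiran‑2‑yl)ethyl]‑7‑hydroxy‑7‑methyl‑11‑methylene‑1,4a,5,6,7,10,11,11a‑octahydrocyclonona[c]pyran‑1‑yl acetate
Conditions: Ac2O, pyridine, DMAP (5 mol %), CH2Cl2, 0 °C
Reagents that add atoms: acetic anhydride CC(=O)OC(C)=O
Why: Acetylation of the secondary allylic alcohol is fast under these conditions while the tertiary C7 alcohol does not react.

**Step 25**
Reactants: 34 (1R,4aS,7S,11aR,8Z)‑4‑[(1R,2R)‑1,2‑diacetoxy‑2‑((2R)‑3,3‑dimethyloxiran‑2‑yl)ethyl]‑7‑hydroxy‑7‑methyl‑11‑methylene‑1,4a,5,6,7,10,11,11a‑octahydrocyclonona[c]pyran‑1‑yl acetate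
Product: 35 (1R,4aS,7S,8R,9R,11aR)‑4‑[(1R,2R)‑1,2‑diacetoxy‑2‑((2R)‑3,3‑dimethyloxiran‑2‑yl)ethyl]‑8,9‑epoxy‑7‑hydroxy‑7‑methyl‑11‑methylene‑decahydrocyclonona[c]pyran‑1‑yl acetate (CNP0134792.1)
Conditions: VO(acac)2 (5 mol %), TBHP (5.5 M in decane, 1.5 equiv), CH2Cl2, 0 °C → rt
Reagents that add atoms: tert‑butyl hydroperoxide CC(C)(C)OO
Why: Hydroxyl‑directed vanadium‑catalysed epoxidation delivers oxygen from the C7 vanadate to the peripheral face of the Z olefin, giving the cis‑oxirane syn to the hydroxyl (8R,9R) and leaving the enol ether and the exocyclic methylene, which carry no allylic hydroxyl, untouched.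

## Compound list

1 | tert‑butyl(but‑3‑yn‑1‑yloxy)dimethylsilane | C#CCCO[Si](C)(C)C(C)(C)C | starting material
2 | [(E)‑4‑(tert‑butyldimethylsilyloxy)‑2‑methylbut‑1‑enyl]dimethylalane | C[Al](C)/C=C(\C)CCO[Si](C)(C)C(C)(C)C | intermediate
3 | (E)‑5‑[(tert‑butyldimethylsilyl)oxy]‑3‑methylpent‑2‑en‑1‑ol | OC/C=C(\C)CCO[Si](C)(C)C(C)(C)C | intermediate
4 | [(2S,3S)‑3‑{2‑[(tert‑butyldimethylsilyl)oxy]ethyl}‑3‑methyloxiran‑2‑yl]methanol | OC[C@@H]1O[C@@]1(C)CCO[Si](C)(C)C(C)(C)C | intermediate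
5 | tert‑butyl{2‑[(2S,3R)‑3‑(iodomethyl)‑2‑methyloxiran‑2‑yl]ethoxy}dimethylsilane | IC[C@@H]1O[C@@]1(C)CCO[Si](C)(C)C(C)(C)C | intermediate
6 | (3S)‑5‑[(tert‑butyldimethylsilyl)oxy]‑3‑methylpent‑1‑en‑3‑ol | C=C[C@@](C)(O)CCO[Si](C)(C)C(C)(C)C | intermediate
7 | (3S)‑3‑methylpent‑4‑ene‑1,3‑diol | C=C[C@@](C)(O)CCO | intermediate
8 | (3S)‑5‑iodo‑3‑methylpent‑1‑en‑3‑ol | C=C[C@@](C)(O)CCI | intermediate
9 | triethyl{[(3S)‑5‑iodo‑3‑methylpent‑1‑en‑3‑yl]oxy}silane | C=C[C@@](C)(O[Si](CC)(CC)CC)CCI | intermediate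
10 | 2,3‑dibromoprop‑1‑ene | C=C(Br)CBr | starting material
11 | vinylmagnesium bromide | C=C[Mg]Br | starting material
12 | 2‑bromopenta‑1,4‑diene | C=C(Br)CC=C | intermediate
13 | furfuryl alcohol | OCc1ccco1 | starting material
14 | 6‑hydroxy‑2H‑pyran‑3(6H)‑one (racemic) | O=C1C=CC(O)OC1 | intermediate
15 | (R)‑6‑(isobutyryloxy)‑2H‑pyran‑3(6H)‑one | O=C1C=C[C@@H](OC(=O)C(C)C)OC1 | intermediate
16 | (S)‑6‑[(4‑methoxybenzyl)oxy]‑2H‑pyran‑3(6H)‑one | O=C1C=C[C@@H](OCc2ccc(OC)cc2)OC1 | intermediate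
17 | penta‑1,4‑dien‑2‑ylmagnesium bromide | C=C(CC=C)[Mg]Br | intermediate
18 | (5R,6S)‑6‑[(4‑methoxybenzyl)oxy]‑5‑(penta‑1,4‑dien‑2‑yl)‑3‑[(trimethylsilyl)oxy]‑5,6‑dihydro‑2H‑pyran | C[Si](C)(C)OC1=C[C@H](C(=C)CC=C)[C@@H](OCc2ccc(OC)cc2)OC1 | intermediate
19 | lithium enolate of the 5,6‑trans pyran‑3‑one (from 18) | [Li]OC1=C[C@H](C(=C)CC=C)[C@@H](OCc2ccc(OC)cc2)OC1 | intermediate
20 | (4S,5R,6S)‑6‑[(4‑methoxybenzyl)oxy]‑4‑[(3S)‑3‑methyl‑3‑(triethylsilyloxy)pent‑4‑en‑1‑yl]‑5‑(penta‑1,4‑dien‑2‑yl)dihydro‑2H‑pyran‑3(4H)‑one | C=C[C@@](C)(O[Si](CC)(CC)CC)CC[C@@H]1C(=O)CO[C@H](OCc2ccc(OC)cc2)[C@H]1C(=C)CC=C | intermediate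
21 | (4S,5R)‑6‑hydroxy‑4‑[(3S)‑3‑methyl‑3‑(triethylsilyloxy)pent‑4‑en‑1‑yl]‑5‑(penta‑1,4‑dien‑2‑yl)dihydro‑2H‑pyran‑3(4H)‑one (anomer mixture) | C=C[C@@](C)(O[Si](CC)(CC)CC)CC[C@@H]1C(=O)COC(O)[C@H]1C(=C)CC=C | intermediate
22 | (2R,3R,4S)‑4‑[(3S)‑3‑methyl‑3‑(triethylsilyloxy)pent‑4‑en‑1‑yl]‑5‑oxo‑3‑(penta‑1,4‑dien‑2‑yl)tetrahydro‑2H‑pyran‑2‑yl acetate | C=C[C@@](C)(O[Si](CC)(CC)CC)CC[C@@H]1C(=O)CO[C@H](OC(C)=O)[C@H]1C(=C)CC=C | intermediate
23 | potassium enolate of 22 (C3=C4) | C=C[C@@](C)(O[Si](CC)(CC)CC)CC[C@@H]1C(O[K])=CO[C@H](OC(C)=O)[C@H]1C(=C)CC=C | intermediate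
24 | (2R,3R,4S)‑4‑[(3S)‑3‑methyl‑3‑(triethylsilyloxy)pent‑4‑en‑1‑yl]‑3‑(penta‑1,4‑dien‑2‑yl)‑5‑(triflyloxy)‑3,4‑dihydro‑2H‑pyran‑2‑yl acetate | C=C[C@@](C)(O[Si](CC)(CC)CC)CC[C@@H]1C(OS(=O)(=O)C(F)(F)F)=CO[C@H](OC(C)=O)[C@H]1C(=C)CC=C | intermediate
25 | (1R,4aS,7S,11aR,8Z)‑7‑methyl‑11‑methylene‑7‑(triethylsilyloxy)‑4‑(triflyloxy)‑1,4a,5,6,7,10,11,11a‑octahydrocyclonona[c]pyran‑1‑yl acetate | C=C1C/C=C\[C@@](C)(O[Si](CC)(CC)CC)CC[C@@H]2C(OS(=O)(=O)C(F)(F)F)=CO[C@H](OC(C)=O)[C@@H]12 | intermediate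
26 | (1R,4aS,7S,11aR,8Z)‑7‑hydroxy‑7‑methyl‑11‑methylene‑4‑(triflyloxy)‑1,4a,5,6,7,10,11,11a‑octahydrocyclonona[c]pyran‑1‑yl acetate | C=C1C/C=C\[C@@](C)(O)CC[C@@H]2C(OS(=O)(=O)C(F)(F)F)=CO[C@H](OC(C)=O)[C@@H]12 | intermediate
27 | 3‑methylbut‑2‑enal | CC(C)=CC=O | starting material
28 | 5‑methylhexa‑1,4‑dien‑3‑ol (racemic) | C=CC(O)C=C(C)C | intermediate
29 | (3R)‑5‑methylhexa‑1,4‑dien‑3‑yl acetate | C=C[C@@H](OC(C)=O)C=C(C)C | intermediate
30 | (1R)‑1‑[(2R)‑3,3‑dimethyloxiran‑2‑yl]prop‑2‑en‑1‑yl acetate | C=C[C@@H](OC(C)=O)[C@H]1OC1(C)C | intermediate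
31 | 1,2,4‑trioxolane (ozonide) of 30 | CC(=O)O[C@H](C1OCOO1)[C@H]2OC2(C)C | intermediate
32 | (1S)‑1‑[(2R)‑3,3‑dimethyloxiran‑2‑yl]‑2‑oxoethyl acetate | O=C[C@@H](OC(C)=O)[C@H]1OC1(C)C | intermediate
33 | (1R,4aS,7S,11aR,8Z)‑4‑[(1R,2R)‑2‑acetoxy‑2‑((2R)‑3,3‑dimethyloxiran‑2‑yl)‑1‑hydroxyethyl]‑7‑hydroxy‑7‑methyl‑11‑methylene‑1,4a,5,6,7,10,11,11a‑octahydrocyclonona[c]pyran‑1‑yl acetate | C=C1C/C=C\[C@@](C)(O)CC[C@@H]2C([C@@H](O)[C@@H](OC(C)=O)[C@H]3OC3(C)C)=CO[C@H](OC(C)=O)[C@@H]12 | intermediate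
34 | (1R,4aS,7S,11aR,8Z)‑4‑[(1R,2R)‑1,2‑diacetoxy‑2‑((2R)‑3,3‑dimethyloxiran‑2‑yl)ethyl]‑7‑hydroxy‑7‑methyl‑11‑methylene‑1,4a,5,6,7,10,11,11a‑octahydrocyclonona[c]pyran‑1‑yl acetate | C=C1C/C=C\[C@@](C)(O)CC[C@@H]2C([C@@H](OC(C)=O)[C@@H](OC(C)=O)[C@H]3OC3(C)C)=CO[C@H](OC(C)=O)[C@@H]12 | intermediate
35 | CNP0134792.1, (1R,4aS,7S,8R,9R,11aR,12R,13R,14R)‑1,12,13‑triacetoxy‑8,9:14,15‑diepoxy‑7‑hydroxy‑xenica‑3,11(19)‑diene | C=C1C[C@H]2O[C@H]2[C@@](C)(O)CC[C@@H]2C([C@@H](OC(C)=O)[C@@H](OC(C)=O)[C@H]3OC3(C)C)=CO[C@H](OC(C)=O)[C@@H]12 | target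

## Step count and risks

Total step count: 25.
Longest linear sequence: 16 steps (steps 1–7, 13–18, 23–25), which is 64 % of the total.

**Step 13 (alkylation of the enolate with an unactivated primary iodide; risk of proton transfer, polyalkylation and low conversion).** The fallback sets out from diol 7 and silyl enol ether 18 and comes back at ketone 20, replacing the SN2 alkylation by an aldol, dehydration and conjugate reduction. Diol 7 is bis‑silylated (TESOTf, 2,6‑lutidine) to (3S)‑3‑methyl‑1,3‑bis(triethylsilyloxy)pent‑4‑ene F1. Swern oxidation, which cleaves and oxidises the primary TES ether directly, gives (3S)‑3‑methyl‑3‑(triethylsilyloxy)pent‑4‑enal F2. Lithium enolate 19 (from 18 and MeLi) adds to F2 at −78 °C to give the β‑hydroxy ketone F3. MsCl/Et3N then DBU gives the exocyclic (E)‑enone F4. Conjugate reduction with Stryker's reagent and a short DBU equilibration to the 4,5‑trans isomer returns 20.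

**Step 17 (nine‑membered ring closure; risk of oligomers, slow closure on the flattened enol‑triflate ring, or the competing seven‑membered closure onto the methylene).** The fallback sets out from ketone 20 and comes back at bicyclic triflate 25, closing the ring before the enol triflate exists. RCM of 20 (Grubbs II, high dilution), in which the saturated chair holds both tethers equatorial and gauche and there is no enol ether on the ring, gives the bicyclic ketone PMB acetal F5. DDQ gives the bicyclic lactol F6. Ac2O/Et3N/DMAP gives the bicyclic keto acetate F7. KHMDS and Comins' reagent then give 25.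

**Step 23 (NHK coupling; risk of poor diastereoselectivity at C12 with the labile α‑acetoxy epoxy‑aldehyde).** The fallback sets out from 33, obtained as a C12 epimer mixture or as the wrong epimer, and comes back at 33 as the single 12R isomer; C12 is set by ketone reduction instead of by the addition. Dess–Martin periodinane/NaHCO3 oxidises the carbinol to the C12 ketone F8 (a vinylogous ester, so C13 is not easily epimerised). Reagent‑controlled reduction (Me‑CBS catalyst with catecholborane, antipode chosen for 12R, or Zn(BH4)2 under chelation control for the anti product) returns 33.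

## Further compounds

F1 | step 13 | (3S)‑3‑methyl‑1,3‑bis(triethylsilyloxy)pent‑4‑ene | C=C[C@@](C)(O[Si](CC)(CC)CC)CCO[Si](CC)(CC)CC
F2 | step 13 | (3S)‑3‑methyl‑3‑(triethylsilyloxy)pent‑4‑enal | C=C[C@@](C)(O[Si](CC)(CC)CC)CC=O
F3 | step 13 | β‑hydroxy ketone: (4R,5R,6S)‑4‑[(3S)‑1‑hydroxy‑3‑methyl‑3‑(triethylsilyloxy)pent‑4‑en‑1‑yl]‑6‑[(4‑methoxybenzyl)oxy]‑5‑(penta‑1,4‑dien‑2‑yl)dihydro‑2H‑pyran‑3(4H)‑one (carbinol epimers) | C=C[C@@](C)(O[Si](CC)(CC)CC)CC(O)[C@@H]1C(=O)CO[C@H](OCc2ccc(OC)cc2)[C@H]1C(=C)CC=C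
F4 | step 13 | exocyclic (E)‑enone: (5S,6S)‑6‑[(4‑methoxybenzyl)oxy]‑4‑[(3S)‑3‑methyl‑3‑(triethylsilyloxy)pent‑4‑en‑1‑ylidene]‑5‑(penta‑1,4‑dien‑2‑yl)dihydro‑2H‑pyran‑3(4H)‑one | C=C[C@@](C)(O[Si](CC)(CC)CC)C/C=C1/C(=O)CO[C@H](OCc2ccc(OC)cc2)[C@H]1C(=C)CC=C
F5 | step 17 | bicyclic ketone PMB acetal: (1S,4aS,7S,11aR,8Z)‑1‑[(4‑methoxybenzyl)oxy]‑7‑methyl‑11‑methylene‑7‑(triethylsilyloxy)‑octahydrocyclonona[c]pyran‑4(3H)‑one | C=C1C/C=C\[C@@](C)(O[Si](CC)(CC)CC)CC[C@@H]2C(=O)CO[C@H](OCc3ccc(OC)cc3)[C@@H]12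
F6 | step 17 | bicyclic lactol: (4aS,7S,11aR,8Z)‑1‑hydroxy‑7‑methyl‑11‑methylene‑7‑(triethylsilyloxy)‑octahydrocyclonona[c]pyran‑4(3H)‑one (anomer mixture) | C=C1C/C=C\[C@@](C)(O[Si](CC)(CC)CC)CC[C@@H]2C(=O)COC(O)[C@@H]12
F7 | step 17 | bicyclic keto acetate: (1R,4aS,7S,11aR,8Z)‑7‑methyl‑11‑methylene‑4‑oxo‑7‑(triethylsilyloxy)‑decahydrocyclonona[c]pyran‑1‑yl acetate | C=C1C/C=C\[C@@](C)(O[Si](CC)(CC)CC)CC[C@@H]2C(=O)CO[C@H](OC(C)=O)[C@@H]12
F8 | step 23 | C12 ketone: (1R,4aS,7S,11aR,8Z)‑4‑[(2S)‑2‑acetoxy‑2‑((2R)‑3,3‑dimethyloxiran‑2‑yl)acetyl]‑7‑hydroxy‑7‑methyl‑11‑methylene‑1,4a,5,6,7,10,11,11a‑octahydrocyclonona[c]pyran‑1‑yl acetate | C=C1C/C=C\[C@@](C)(O)CC[C@@H]2C(C(=O)[C@@H](OC(C)=O)[C@H]3OC3(C)C)=CO[C@H](OC(C)=O)[C@@H]12
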